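**Plan**

1. Retrosynthetic cuts, in order: the six MOM ethers; the aryl C–O bond O1–C8a of the dioxane (O1 is the oxygen on C2, the carbon that carries the catechol ring; C8a is the benzo carbon meta to the styryl arm on C7); the carbinol C–H (back to a ketone); the O4–C3 bond (phenoxide plus α-bromoketone); the stilbene C–C bond (Heck pair) and the aryl–CH2 bond of the deoxybenzoin (ketone α-arylation).
2. Forward: the chain is built first (deoxybenzoin, then its α-bromide; separately the E-stilbene arm is put on 2-bromo-4-iodophenol; the halves are joined through O4), the ketone is reduced, and the only ring made in the route, the 1,4-dioxane, is closed last onto the benzo ring.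
3. Enabling feature: the two dioxane oxygens sit on adjacent benzo carbons C4a and C8a, O4 para and O1 meta to C7. A phenol carrying Br ortho and the arm para to its OH therefore fixes which oxygen goes where, and leaves the C2 hydroxyl placed for a six-membered aryl C–O closure onto the brominated carbon.
4. Stereochemistry: C2 and C3 are set together as the threo (1R,2R) alcohol by Ru-catalysed asymmetric transfer hydrogenation with dynamic kinetic resolution of the racemic α-aryloxy ketone. The ring closure breaks no bond at either sp3 carbon, so threo is carried into trans-(2R,3R); the E-olefin comes from the Heck step.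

Key step: step 9

Remark: target locants are taken as O1–C2(3,4-dihydroxyphenyl)–C3(3,5-dihydroxyphenyl)–O4 with the styryl arm on C7; compounds 1, 3 and 9 and all reagents are taken as commercial.

**Route**

Step 1
Reactants: 1 5-bromobenzene-1,3-diol
Product: 2 1-bromo-3,5-bis(methoxymethoxy)benzene
Conditions: MOMCl (2.5 equiv), i-Pr2NEt (3 equiv), DMF, 0 °C to rt
Reagents that add atoms: chloromethyl methyl ether (MOMCl), COCCl
Why: Williamson-type O-alkylation of both phenols by the reactive α-chloro ether should give the base-stable MOM acetals, which can be removed at the end with protic acid, without Lewis acid or hydrogenolysis.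

Step 2
Reactants: 3 1-(3,4-dihydroxyphenyl)ethan-1-one
Product: 4 1-[3,4-bis(methoxymethoxy)phenyl]ethan-1-one
Conditions: MOMCl (2.5 equiv), i-Pr2NEt (3 equiv), DMF, 0 °C to rt
Reagents that add atoms: chloromethyl methyl ether (MOMCl), COCCl
Why: The same Williamson-type O-alkylation should protect the catechol, the phenols being far more acidic than the methyl ketone.

Step 3
Reactants: 2 1-bromo-3,5-bis(methoxymethoxy)benzene; 4 1-[3,4-bis(methoxymethoxy)phenyl]ethan-1-one
Product: 5 1-[3,4-bis(methoxymethoxy)phenyl]-2-[3,5-bis(methoxymethoxy)phenyl]ethan-1-one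
Conditions: Pd2(dba)3 (1.5 mol%), Xantphos (3.6 mol%), NaOt-Bu (2.2 equiv), 4 in slight excess, THF, 70 °C; aq NH4Cl
Reagents that add atoms: none
Why: Palladium-catalysed α-arylation of a methyl ketone enolate (Buchwald–Hartwig type) should join the two aryl units, the product being held as its more acidic enolate, which disfavours a second arylation.

Step 4
Reactants: 5 1-[3,4-bis(methoxymethoxy)phenyl]-2-[3,5-bis(methoxymethoxy)phenyl]ethan-1-one
Product: 7 rac-2-bromo-1-[3,4-bis(methoxymethoxy)phenyl]-2-[3,5-bis(methoxymethoxy)phenyl]ethan-1-one, via lithium enolate 6 (not isolated)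
Conditions: LiN(SiMe3)2 (1.05 equiv), THF, −78 °C; then transfer into NBS (1.05 equiv), THF, −78 °C; aq NH4Cl
Reagents that add atoms: N-bromosuccinimide (NBS), O=C1CCC(=O)N1Br
Why: Electrophilic α-bromination of the preformed lithium enolate should outrun bromination of the electron-rich rings and avoids HBr that would cleave MOM ethers; the new centre is racemic, which is harmless because it is equilibrated in step 8.

Step 5
Reactants: 2 1-bromo-3,5-bis(methoxymethoxy)benzene
Product: 8 1-ethenyl-3,5-bis(methoxymethoxy)benzene
Conditions: vinylboronic acid pinacol ester (1.3 equiv), PdCl2(dppf) (3 mol%), K2CO3, 1,4-dioxane/H2O, 85 °C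
Reagents that add atoms: vinylboronic acid pinacol ester, C=CB1OC(C)(C)C(C)(C)O1
Why: Suzuki–Miyaura vinylation of the aryl bromide should give the styrene needed for the stilbene arm.

Step 6
Reactants: 8 1-ethenyl-3,5-bis(methoxymethoxy)benzene; 9 2-bromo-4-iodophenol
Product: 10 2-bromo-4-{(E)-2-[3,5-bis(methoxymethoxy)phenyl]ethenyl}phenol
Conditions: Pd(OAc)2 (3 mol%), Et3N, DMF, 80 °C
Reagents that add atoms: none
Why: In this Heck reaction zerovalent palladium should insert into the C–I bond in preference to the hindered, electron-rich C–Br bond, and syn insertion followed by syn β-hydride elimination should give the E-stilbene.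

Step 7
Reactants: 7 rac-2-bromo-1-[3,4-bis(methoxymethoxy)phenyl]-2-[3,5-bis(methoxymethoxy)phenyl]ethan-1-one; 10 2-bromo-4-{(E)-2-[3,5-bis(methoxymethoxy)phenyl]ethenyl}phenol
Product: 11 rac-2-(2-bromo-4-{(E)-2-[3,5-bis(methoxymethoxy)phenyl]ethenyl}phenoxy)-1-[3,4-bis(methoxymethoxy)phenyl]-2-[3,5-bis(methoxymethoxy)phenyl]ethan-1-one
Conditions: K2CO3, acetone, rt
Reagents that add atoms: none
Why: SN2 displacement (Williamson ether synthesis) of the activated benzylic α-keto bromide by the phenoxide should fix the future O4 on the carbon bearing the 3,5-dioxygenated ring, which defines the regiochemistry of the dioxane before any ring exists.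

Step 8
Reactants: 11 rac-2-(2-bromo-4-{(E)-2-[3,5-bis(methoxymethoxy)phenyl]ethenyl}phenoxy)-1-[3,4-bis(methoxymethoxy)phenyl]-2-[3,5-bis(methoxymethoxy)phenyl]ethan-1-one
Product: 12 (1R,2R)-2-(2-bromo-4-{(E)-2-[3,5-bis(methoxymethoxy)phenyl]ethenyl}phenoxy)-1-[3,4-bis(methoxymethoxy)phenyl]-2-[3,5-bis(methoxymethoxy)phenyl]ethan-1-ol
Conditions: RuCl[(S,S)-TsDPEN](p-cymene) (2 mol%), HCO2H/Et3N (5:2 azeotrope), DMF, 40 °C
Reagents that add atoms: none
Why: In this Noyori–Ikariya asymmetric transfer hydrogenation with dynamic kinetic resolution the acidic α-C–H (α-aryl, α-aryloxy, α-keto) should epimerise faster than hydride transfer, the (S,S)-catalyst should set the (1R) carbinol, and a polar Felkin–Anh arrangement with the aryloxy group anti to the incoming hydride should select the (2R) ketone, by analogy with the reduction of racemic benzoin to (R,R)-hydrobenzoin by the same catalyst, so that both stereocentres arise as the threo (1R,2R) pair.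

Step 9
Reactants: 12 (1R,2R)-2-(2-bromo-4-{(E)-2-[3,5-bis(methoxymethoxy)phenyl]ethenyl}phenoxy)-1-[3,4-bis(methoxymethoxy)phenyl]-2-[3,5-bis(methoxymethoxy)phenyl]ethan-1-ol
Product: 13 (2R,3R)-2-[3,4-bis(methoxymethoxy)phenyl]-3-[3,5-bis(methoxymethoxy)phenyl]-7-{(E)-2-[3,5-bis(methoxymethoxy)phenyl]ethenyl}-2,3-dihydro-1,4-benzodioxine
Conditions: CuI (10 mol%), 3,4,7,8-tetramethyl-1,10-phenanthroline (20 mol%), Cs2CO3 (2 equiv), toluene (high dilution), 110 °C, argon
Reagents that add atoms: none
Why: Cs2CO3 should convert the C1 hydroxyl into an alkoxide on the phenanthroline-bound monovalent copper centre, the neighbouring aryl C–Br bond should add oxidatively to give a seven-membered aryl(alkoxo) trivalent copper chelate, and C–O reductive elimination should form the O1–C8a bond and return the catalyst. The closest known reaction type is the Ullmann-type copper-catalysed O-arylation of secondary alcohols with aryl bromides, whose intramolecular form is an established entry to 2,3-dihydro-1,4-benzodioxines. The one ring formed, the six-membered dioxane, closes in a 6-exo sense by attack of the side-chain oxygen on the ipso carbon with loss of bromide. No new stereocentre is created: no bond at either sp3 carbon is broken, so the threo (1R,2R) alcohol should pass with retention into the trans (2R,3R) ring. The step needs regioselectivity (which oxygen ends para to the styryl arm), preference for cyclisation over intermolecular etherification and over oxidation of the benzylic carbinol, and stereochemical integrity. These are secured by the bromine sitting ortho to the preformed ether oxygen, by the six-membered geometry, dilution and the lack of easy β-hydride elimination at copper, and by a carbonate base too weak to deprotonate either benzylic C–H.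

Step 10
Reactants: 13 (2R,3R)-2-[3,4-bis(methoxymethoxy)phenyl]-3-[3,5-bis(methoxymethoxy)phenyl]-7-{(E)-2-[3,5-bis(methoxymethoxy)phenyl]ethenyl}-2,3-dihydro-1,4-benzodioxine
Product: 14 cassigarol E, (2R,3R)-2-(3,4-dihydroxyphenyl)-3-(3,5-dihydroxyphenyl)-7-[(E)-2-(3,5-dihydroxyphenyl)ethenyl]-2,3-dihydro-1,4-benzodioxine
Conditions: HCl (2 M) in MeOH, rt to 40 °C, argon
Reagents that add atoms: none
Why: Acid-catalysed acetal exchange with methanol (MOM cleavage) should free all six phenols under protic conditions mild enough to leave the benzylic C–O bonds of the dioxane, both stereocentres and the E-olefin untouched.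

**Compound list**

1 | 5-bromobenzene-1,3-diol | Oc1cc(O)cc(Br)c1 | starting material
2 | 1-bromo-3,5-bis(methoxymethoxy)benzene | COCOc1cc(OCOC)cc(Br)c1 | intermediate
3 | 1-(3,4-dihydroxyphenyl)ethan-1-one | CC(=O)c1ccc(O)c(O)c1 | starting material
4 | 1-[3,4-bis(methoxymethoxy)phenyl]ethan-1-one | CC(=O)c1ccc(OCOC)c(OCOC)c1 | intermediate
5 | 1-[3,4-bis(methoxymethoxy)phenyl]-2-[3,5-bis(methoxymethoxy)phenyl]ethan-1-one | O=C(Cc1cc(OCOC)cc(OCOC)c1)c1ccc(OCOC)c(OCOC)c1 | intermediate
6 | lithium (Z)-enolate of 5 (not isolated) | [Li+].[O-]/C(=C\c1cc(OCOC)cc(OCOC)c1)c1ccc(OCOC)c(OCOC)c1 | intermediate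
7 | rac-2-bromo-1-[3,4-bis(methoxymethoxy)phenyl]-2-[3,5-bis(methoxymethoxy)phenyl]ethan-1-one | O=C(C(Br)c1cc(OCOC)cc(OCOC)c1)c1ccc(OCOC)c(OCOC)c1 | intermediate
8 | 1-ethenyl-3,5-bis(methoxymethoxy)benzene | C=Cc1cc(OCOC)cc(OCOC)c1 | intermediate
9 | 2-bromo-4-iodophenol | Oc1ccc(I)cc1Br | starting material
10 | 2-bromo-4-{(E)-2-[3,5-bis(methoxymethoxy)phenyl]ethenyl}phenol | Oc1ccc(/C=C/c2cc(OCOC)cc(OCOC)c2)cc1Br | intermediate
11 | racemic α-aryloxy ketone (name as in step 7) | O=C(C(Oc1ccc(/C=C/c2cc(OCOC)cc(OCOC)c2)cc1Br)c1cc(OCOC)cc(OCOC)c1)c1ccc(OCOC)c(OCOC)c1 | intermediate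
12 | (1R,2R) threo aryloxy alcohol (name as in step 8) | COCOc1cc(OCOC)cc(/C=C/c2ccc(O[C@H](c3cc(OCOC)cc(OCOC)c3)[C@H](O)c3ccc(OCOC)c(OCOC)c3)c(Br)c2)c1 | intermediate
13 | (2R,3R) hexa-MOM benzodioxine (name as in step 9) | COCOc1cc(OCOC)cc(/C=C/c2ccc3c(c2)O[C@H](c2ccc(OCOC)c(OCOC)c2)[C@@H](c2cc(OCOC)cc(OCOC)c2)O3)c1 | intermediate
14 | cassigarol E | Oc1cc(O)cc(/C=C/c2ccc3c(c2)O[C@H](c2ccc(O)c(O)c2)[C@@H](c2cc(O)cc(O)c2)O3)c1 | target

**Count and risks**

Total steps: 10. Longest linear sequence: 7 steps (steps 1, 3, 4, 7, 8, 9, 10).

Step 8. Epimerisation of the α-centre may be slower than reduction, so that the dynamic resolution stalls, or the bulky 2-bromoaryloxy group may fail to take the anti position, which would erode threo selection. The fallback sets out from 11: reduction with LiBH(s-Bu)3 in THF at −78 °C, where polar Felkin–Anh control should favour the threo alcohol as the racemate, that is 12 together with its mirror image, the (1S,2S)-alcohol F1. Preparative chromatography on a chiral stationary phase would then separate F1 and deliver 12, where the route resumes before step 9.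

Step 9. Oxidative addition at the hindered, electron-rich C–Br bond may be slow, which would open the way to protodebromination, intermolecular etherification or thermal damage at 110 °C. The fallback sets out from 12 and reverses the polarity of the aryl carbon: Miyaura borylation (B2pin2, PdCl2(dppf), KOAc, 1,4-dioxane, 80 °C) should give the arylboronic pinacol ester F2. A Chan–Lam oxidative coupling (Cu(OAc)2, pyridine, molecular sieves, air, CH2Cl2, rt) should then close the same O1–C8a bond at room temperature and return to the route at 13.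

Step 4. The enolate may attack bromoketone already formed (self-alkylation), bromination may go twice, or the 3,5-dioxygenated ring may be brominated; elimination or decomposition of the labile bromide in step 7 belongs to the same risk. The fallback sets out from 5 and avoids the halide: Regitz diazo transfer (4-acetamidobenzenesulfonyl azide, DBU, MeCN, rt) should give the diazoketone F3. Rh2(OAc)4-catalysed O–H insertion of its carbenoid into phenol 10 (CH2Cl2, rt) should then give 11 directly, so the route is rejoined at 11 and compound 7 and step 7 are bypassed.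

**Further compounds**

F1 | step 8 | (1S,2S)-2-(2-bromo-4-{(E)-2-[3,5-bis(methoxymethoxy)phenyl]ethenyl}phenoxy)-1-[3,4-bis(methoxymethoxy)phenyl]-2-[3,5-bis(methoxymethoxy)phenyl]ethan-1-ol | COCOc1cc(OCOC)cc(/C=C/c2ccc(O[C@@H](c3cc(OCOC)cc(OCOC)c3)[C@@H](O)c3ccc(OCOC)c(OCOC)c3)c(Br)c2)c1
F2 | step 9 | (1R,2R)-1-[3,4-bis(methoxymethoxy)phenyl]-2-[3,5-bis(methoxymethoxy)phenyl]-2-[4-{(E)-2-[3,5-bis(methoxymethoxy)phenyl]ethenyl}-2-(4,4,5,5-tetramethyl-1,3,2-dioxaborolan-2-yl)phenoxy]ethan-1-ol | COCOc1cc(OCOC)cc(/C=C/c2ccc(O[C@H](c3cc(OCOC)cc(OCOC)c3)[C@H](O)c3ccc(OCOC)c(OCOC)c3)c(B3OC(C)(C)C(C)(C)O3)c2)c1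
F3 | step 4 | 2-diazo-1-[3,4-bis(methoxymethoxy)phenyl]-2-[3,5-bis(methoxymethoxy)phenyl]ethan-1-one | O=C(C(=[N+]=[N-])c1cc(OCOC)cc(OCOC)c1)c1ccc(OCOC)c(OCOC)c1
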